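The plan rests on cutting the 2,2-dimethylpyran ring of the chroman at C4–C3 and O1–C2. Its benzylic C4 hangs on C4a, next to the biaryl carbon C5, and O1 on C8a lies para to the prenyl-bearing C6, an arrangement that an ortho-quinone methide of ring B and isobutene can assemble directly. One thermal hetero-Diels–Alder step forms both bonds and closes the pyran ring from salicyl alcohol 11, a 5-bromoresorcinol derivative that already carries the prenyl group, a TIPS ether and the bromine handle. The bromide then becomes an alkyne that is joined to a chiral iodoresorcinol (ring A) by Sonogashira heteroannulation.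

Key step: step 9

Remark: silylation of 5-bromo-4-prenylresorcinol itself would go to the unhindered hydroxyl, so that hydroxyl is carried as a MOM ether through the Claisen shift and the hindered phenol is silylated alone; TIPS is chosen for its stability to heat, base and organolithium reagents.
Assumption: ethyl N,N-diisopropylcarbamate 23 and (+)-sparteine are purchased; phenolic MOM groups are removed with TMSOTf and 2,2'-bipyridyl, because protic acid would add a free phenol to the neighbouring isopropenyl group.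

Step 1
Reactants: 1 5-bromoresorcinol
Product: 2 3-bromo-5-(methoxymethoxy)phenol
Conditions: MOMCl (0.5 equiv), i-Pr2NEt, CH2Cl2/THF, 0 °C → rt
Reagents that add atoms: chloromethyl methyl ether (MOMCl), COCCl
Why: Williamson-type monoalkylation of the symmetric diol with a deficit of MOMCl should give mainly the mono-ether (statistical desymmetrisation, unreacted diol recovered), and the MOM group keeps this oxygen masked and electron-donating for the Claisen step.

Step 2
Reactants: 2 3-bromo-5-(methoxymethoxy)phenol, 3 3-chloro-3-methylbut-1-yne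
Product: 4 1-bromo-3-(methoxymethoxy)-5-[(2-methylbut-3-yn-2-yl)oxy]benzene
Conditions: DBU, CuCl2 (cat.), MeCN, 0 °C
Reagents that add atoms: none
Why: Copper-catalysed propargylic etherification of a phenol with a tertiary propargylic chloride is the standard entry to aryl 1,1-dimethylpropargyl ethers.

Step 3
Reactants: 4 1-bromo-3-(methoxymethoxy)-5-[(2-methylbut-3-yn-2-yl)oxy]benzene
Product: 5 1-bromo-3-(methoxymethoxy)-5-[(2-methylbut-3-en-2-yl)oxy]benzene
Conditions: H2 (1 atm), Pd/CaCO3 poisoned with Pb(OAc)2, quinoline, EtOAc, rt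
Reagents that add atoms: none
Why: Semihydrogenation over lead-poisoned palladium should stop at the alkene and leave the aryl bromide and the MOM ether untouched.

Step 4
Reactants: 5 1-bromo-3-(methoxymethoxy)-5-[(2-methylbut-3-en-2-yl)oxy]benzene
Product: 6 3-bromo-5-(methoxymethoxy)-2-(3-methylbut-2-enyl)phenol
Conditions: xylenes (degassed), 130 °C
Reagents that add atoms: none
Why: The aromatic Claisen rearrangement ([3,3] shift) of the 1,1-dimethylallyl ether delivers a prenyl group to an ortho carbon, and both meta substituents (bromine, which draws the shift toward itself, and the alkoxy group, which directs para to itself) should favour the carbon beside bromine, the minor isomer being removed by chromatography.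

Step 5
Reactants: 6 3-bromo-5-(methoxymethoxy)-2-(3-methylbut-2-enyl)phenol
Product: 7 [3-bromo-5-(methoxymethoxy)-2-(3-methylbut-2-enyl)phenoxy]triisopropylsilane
Conditions: TIPSCl, imidazole, DMF, 40 °C
Reagents that add atoms: triisopropylsilyl chloride (TIPSCl), CC(C)[Si](Cl)(C(C)C)C(C)C
Why: Silylation of the only free hydroxyl places the silyl group on the hindered oxygen next to the prenyl group, which direct silylation of the diol would not do.

Step 6
Reactants: 7 [3-bromo-5-(methoxymethoxy)-2-(3-methylbut-2-enyl)phenoxy]triisopropylsilane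
Product: 9 3-bromo-4-(3-methylbut-2-enyl)-5-(triisopropylsilyloxy)phenol, via aryl trimethylsilyl ether 8 (not isolated)
Conditions: TMSOTf, 2,2'-bipyridyl, CH2Cl2, 0 °C → rt; then H2O
Reagents that add atoms: none
Why: Silyl triflate and bipyridyl convert an aryl MOM ether into the aryl trimethylsilyl ether under buffered aprotic conditions, and water then frees the phenol, so the prenyl alkene and the TIPS ether should survive.

Step 7
Reactants: 9 3-bromo-4-(3-methylbut-2-enyl)-5-(triisopropylsilyloxy)phenol
Product: 10 2-bromo-6-hydroxy-3-(3-methylbut-2-enyl)-4-(triisopropylsilyloxy)benzaldehyde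
Conditions: MgCl2, Et3N, (CH2O)n, MeCN, 80 °C
Reagents that add atoms: paraformaldehyde (formaldehyde), C=O
Why: Magnesium-mediated ortho-formylation delivers formaldehyde through the magnesium phenoxide to an ortho carbon, and the carbon para to the silyloxy group (beside bromine) should be preferred over the one wedged between the hydroxyl and the bulky TIPS ether, as with 3-alkoxyphenols.

Step 8
Reactants: 10 2-bromo-6-hydroxy-3-(3-methylbut-2-enyl)-4-(triisopropylsilyloxy)benzaldehyde
Product: 11 3-bromo-2-(hydroxymethyl)-4-(3-methylbut-2-enyl)-5-(triisopropylsilyloxy)phenol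
Conditions: NaBH4, THF/MeOH, 0 °C
Reagents that add atoms: none
Why: Borohydride reduction of the salicylaldehyde gives the salicyl alcohol without touching the bromide, the alkene or the silyl ether.

Step 9
Reactants: 11 3-bromo-2-(hydroxymethyl)-4-(3-methylbut-2-enyl)-5-(triisopropylsilyloxy)phenol, 12 isobutene
Product: 14 5-bromo-2,2-dimethyl-6-(3-methylbut-2-enyl)-7-(triisopropylsilyloxy)chroman, via ortho-quinone methide 13 (not isolated)
Conditions: isobutene (ca. 40 equiv, condensed), PhMe, sealed steel autoclave, 155 °C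
Reagents that add atoms: none
Why: Heating the salicyl alcohol should expel water by 1,4-elimination to give the ortho-quinone methide 13, an electron-poor oxa-diene that isobutene captures in an inverse-electron-demand hetero-Diels–Alder reaction, with re-aromatisation of ring B as driving force. The closest known reaction type is the thermal [4+2] cycloaddition of ortho-quinone methides with 1,1-disubstituted alkenes, which gives 2,2-dialkylchromans. The pyran ring is closed by intermolecular [4+2] annulation, concerted but asynchronous, the C4–C3 bond forming ahead of the O1–C2 bond, and no stereocenter is created. The step needs regioselectivity, which the polarisation of both partners secures: the nucleophilic CH2 terminus of isobutene meets the electrophilic exocyclic CH2, and oxygen closes onto the tertiary carbon that carries the developing positive charge. It also needs chemoselectivity over self-condensation of 13 and over capture by a prenyl alkene: the large excess of isobutene serves this, the prenyl group cannot reach the methylene of its own molecule across the bromine-bearing carbon, and the silyl ether on the oxygen para to the benzylic carbon shuts off the para-quinone methide tautomer.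

Step 10
Reactants: 14 5-bromo-2,2-dimethyl-6-(3-methylbut-2-enyl)-7-(triisopropylsilyloxy)chroman
Product: 16 2,2-dimethyl-6-(3-methylbut-2-enyl)-7-(triisopropylsilyloxy)chroman-5-carbaldehyde, via aryllithium 15 (not isolated)
Conditions: t-BuLi (2.1 equiv), THF, −78 °C; DMF, −78 → 0 °C; H2O
Reagents that add atoms: N,N-dimethylformamide (DMF), CN(C)C=O
Why: Bromine–lithium exchange is fast even for a di-ortho-substituted aryl bromide at −78 °C, and formylation of the aryllithium with DMF gives the aldehyde.

Step 11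
Reactants: 16 2,2-dimethyl-6-(3-methylbut-2-enyl)-7-(triisopropylsilyloxy)chroman-5-carbaldehyde
Product: 17 5-ethynyl-2,2-dimethyl-6-(3-methylbut-2-enyl)-7-(triisopropylsilyloxy)chroman
Conditions: MeC(O)C(N2)P(O)(OMe)2, K2CO3, MeOH/THF, 0 °C → rt
Reagents that add atoms: dimethyl (1-diazo-2-oxopropyl)phosphonate, CC(=O)C(=[N+]=[N-])P(=O)(OC)OC
Why: Seyferth–Gilbert homologation with the diazophosphonate converts the aldehyde into the terminal alkyne under mild carbonate conditions that the aryl TIPS ether should tolerate.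

Step 12
Reactants: 18 phloroglucinol
Product: 19 5-(triisopropylsilyloxy)benzene-1,3-diol
Conditions: TIPSCl (0.33 equiv), imidazole, DMF, 0 °C → rt
Reagents that add atoms: triisopropylsilyl chloride (TIPSCl), CC(C)[Si](Cl)(C(C)C)C(C)C
Why: Statistical monosilylation of the symmetric triol, used in excess and washed out with water afterwards, marks the one oxygen that must not become the furan oxygen.

Step 13
Reactants: 19 5-(triisopropylsilyloxy)benzene-1,3-diol
Product: 20 [3,5-bis(methoxymethoxy)phenoxy]triisopropylsilane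
Conditions: MOMCl, i-Pr2NEt, CH2Cl2, 0 °C → rt
Reagents that add atoms: chloromethyl methyl ether (MOMCl), COCCl
Why: Williamson-type MOM protection of both remaining phenols installs the two directing groups for metalation.

Step 14
Reactants: 20 [3,5-bis(methoxymethoxy)phenoxy]triisopropylsilane
Product: 22 2-[2,6-bis(methoxymethoxy)-4-(triisopropylsilyloxy)phenyl]-4,4,5,5-tetramethyl-1,3,2-dioxaborolane, via aryllithium 21 (not isolated)
Conditions: n-BuLi, THF, 0 °C; i-PrOBpin, −78 °C → rt
Reagents that add atoms: 2-isopropoxy-4,4,5,5-tetramethyl-1,3,2-dioxaborolane (i-PrOBpin), CC(C)OB1OC(C)(C)C(C)(C)O1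
Why: Directed ortho-metalation should occur at the carbon flanked by both MOM ethers and not next to the bulky, non-coordinating silyl ether, and the aryllithium is borylated by the isopropoxy boronate.

Step 15
Reactants: 22 2-[2,6-bis(methoxymethoxy)-4-(triisopropylsilyloxy)phenyl]-4,4,5,5-tetramethyl-1,3,2-dioxaborolane, 23 ethyl N,N-diisopropylcarbamate
Product: 26 2-{(1S)-1-[2,6-bis(methoxymethoxy)-4-(triisopropylsilyloxy)phenyl]ethyl}-4,4,5,5-tetramethyl-1,3,2-dioxaborolane, via lithiated carbamate 24 (not isolated), via boronate complex 25 (not isolated)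
Conditions: 23, s-BuLi, (+)-sparteine, Et2O, −78 °C; then 22, −78 °C; MgBr2·OEt2, 35 °C
Reagents that add atoms: none
Why: Lithiation–borylation: (+)-sparteine-controlled deprotonation should give the (R)-lithiated carbamate, which adds to boron with retention, and the 1,2-metalate rearrangement then moves the aryl group to carbon with inversion while the carbamate leaves, which sets the benzylic stereocenter as (S).

Step 16
Reactants: 26 2-{(1S)-1-[2,6-bis(methoxymethoxy)-4-(triisopropylsilyloxy)phenyl]ethyl}-4,4,5,5-tetramethyl-1,3,2-dioxaborolane, 27 2-bromopropene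
Product: 30 {3,5-bis(methoxymethoxy)-4-[(2R)-3-methylbut-3-en-2-yl]phenoxy}triisopropylsilane, via isopropenyllithium 28 (not isolated), via alkenylboronate complex 29 (not isolated)
Conditions: 27, t-BuLi (2 equiv), THF, −78 °C; then 26, −78 °C; I2, MeOH, −78 °C; NaOMe, −78 → 0 °C
Reagents that add atoms: none
Why: Zweifel olefination: iodine triggers 1,2-migration of the benzylic carbon from boron to the alkenyl carbon with retention, and methoxide-induced anti elimination gives the 1,1-disubstituted alkene, so the (S)-boronic ester becomes the (R)-alkene (the descriptor changes only through the priority rules).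

Step 17
Reactants: 30 {3,5-bis(methoxymethoxy)-4-[(2R)-3-methylbut-3-en-2-yl]phenoxy}triisopropylsilane
Product: 31 {2-iodo-3,5-bis(methoxymethoxy)-4-[(2R)-3-methylbut-3-en-2-yl]phenoxy}triisopropylsilane
Conditions: NIS (1.05 equiv), MeCN, 0 °C, dark
Reagents that add atoms: N-iodosuccinimide (NIS), O=C1CCC(=O)N1I
Why: Electrophilic aromatic iodination should take place on the trioxygenated ring, which is far more nucleophilic than the 1,1-disubstituted alkene, and the two open ring positions are equivalent, so one mono-iodide results.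

Step 18
Reactants: 31 {2-iodo-3,5-bis(methoxymethoxy)-4-[(2R)-3-methylbut-3-en-2-yl]phenoxy}triisopropylsilane
Product: 33 4-iodo-2-[(2R)-3-methylbut-3-en-2-yl]-5-(triisopropylsilyloxy)benzene-1,3-diol, via bis(trimethylsilyl) ether 32 (not isolated)
Conditions: TMSOTf, 2,2'-bipyridyl, CH2Cl2, 0 °C → rt; then H2O
Reagents that add atoms: none
Why: The same buffered MOM-to-silyl exchange frees both phenols only on aqueous quench, so no protic acid is present that could add a phenol to the isopropenyl group, and the TIPS ether stays.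

Step 19
Reactants: 33 4-iodo-2-[(2R)-3-methylbut-3-en-2-yl]-5-(triisopropylsilyloxy)benzene-1,3-diol, 17 5-ethynyl-2,2-dimethyl-6-(3-methylbut-2-enyl)-7-(triisopropylsilyloxy)chroman
Product: 35 2-[2,2-dimethyl-6-(3-methylbut-2-enyl)-7-(triisopropylsilyloxy)chroman-5-yl]-7-[(2R)-3-methylbut-3-en-2-yl]-4-(triisopropylsilyloxy)-1-benzofuran-6-ol, via alkynylphenol 34 (not isolated)
Conditions: Pd(PPh3)2Cl2 (5 mol%), CuI (5 mol%), Et3N, DMF (degassed), 60 °C
Reagents that add atoms: none
Why: Sonogashira coupling followed in the same flask by 5-endo-dig cyclisation of the ortho-alkynylphenol (Castro–Stephens-type heteroannulation) gives the 2-arylbenzofuran, and only the free hydroxyl ortho to the alkyne can close because the other flanking oxygen is silylated, which fixes the furan oxygen next to the chiral side chain.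

Step 20
Reactants: 35 2-[2,2-dimethyl-6-(3-methylbut-2-enyl)-7-(triisopropylsilyloxy)chroman-5-yl]-7-[(2R)-3-methylbut-3-en-2-yl]-4-(triisopropylsilyloxy)-1-benzofuran-6-ol
Product: 36 2-[7-hydroxy-2,2-dimethyl-6-(3-methylbut-2-enyl)chroman-5-yl]-7-[(2R)-3-methylbut-3-en-2-yl]-1-benzofuran-4,6-diol
Conditions: Bu4NF, AcOH, THF, 0 °C → rt
Reagents that add atoms: none
Why: Fluoride cleaves both aryl TIPS ethers, and the acetic acid buffer keeps the medium close to neutral, so neither alkene nor the benzylic stereocenter should be affected.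

Compound list
1 | 5-bromoresorcinol (5-bromobenzene-1,3-diol) | Oc1cc(O)cc(Br)c1 | starting material
2 | 3-bromo-5-(methoxymethoxy)phenol | COCOc1cc(O)cc(Br)c1 | intermediate
3 | 3-chloro-3-methylbut-1-yne | C#CC(C)(C)Cl | starting material
4 | 1-bromo-3-(methoxymethoxy)-5-[(2-methylbut-3-yn-2-yl)oxy]benzene | COCOc1cc(OC(C)(C)C#C)cc(Br)c1 | intermediate
5 | 1-bromo-3-(methoxymethoxy)-5-[(2-methylbut-3-en-2-yl)oxy]benzene | COCOc1cc(OC(C)(C)C=C)cc(Br)c1 | intermediate
6 | 3-bromo-5-(methoxymethoxy)-2-(3-methylbut-2-enyl)phenol | COCOc1cc(O)c(CC=C(C)C)c(Br)c1 | intermediate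
7 | [3-bromo-5-(methoxymethoxy)-2-(3-methylbut-2-enyl)phenoxy]triisopropylsilane | COCOc1cc(O[Si](C(C)C)(C(C)C)C(C)C)c(CC=C(C)C)c(Br)c1 | intermediate
8 | [3-bromo-4-(3-methylbut-2-enyl)-5-(triisopropylsilyloxy)phenoxy]trimethylsilane | C[Si](C)(C)Oc1cc(O[Si](C(C)C)(C(C)C)C(C)C)c(CC=C(C)C)c(Br)c1 | intermediate
9 | 3-bromo-4-(3-methylbut-2-enyl)-5-(triisopropylsilyloxy)phenol | Oc1cc(O[Si](C(C)C)(C(C)C)C(C)C)c(CC=C(C)C)c(Br)c1 | intermediate
10 | 2-bromo-6-hydroxy-3-(3-methylbut-2-enyl)-4-(triisopropylsilyloxy)benzaldehyde | O=Cc1c(O)cc(O[Si](C(C)C)(C(C)C)C(C)C)c(CC=C(C)C)c1Br | intermediate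
11 | 3-bromo-2-(hydroxymethyl)-4-(3-methylbut-2-enyl)-5-(triisopropylsilyloxy)phenol | OCc1c(O)cc(O[Si](C(C)C)(C(C)C)C(C)C)c(CC=C(C)C)c1Br | intermediate
12 | isobutene (2-methylpropene) | C=C(C)C | starting material
13 | 5-bromo-6-methylidene-4-(3-methylbut-2-enyl)-3-(triisopropylsilyloxy)cyclohexa-2,4-dien-1-one (ortho-quinone methide) | C=C1C(=O)C=C(O[Si](C(C)C)(C(C)C)C(C)C)C(CC=C(C)C)=C1Br | intermediate
14 | 5-bromo-2,2-dimethyl-6-(3-methylbut-2-enyl)-7-(triisopropylsilyloxy)chroman | Brc1c(CC=C(C)C)c(O[Si](C(C)C)(C(C)C)C(C)C)cc2c1CCC(C)(C)O2 | intermediate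
15 | [2,2-dimethyl-6-(3-methylbut-2-enyl)-7-(triisopropylsilyloxy)chroman-5-yl]lithium | [Li]c1c(CC=C(C)C)c(O[Si](C(C)C)(C(C)C)C(C)C)cc2c1CCC(C)(C)O2 | intermediate
16 | 2,2-dimethyl-6-(3-methylbut-2-enyl)-7-(triisopropylsilyloxy)chroman-5-carbaldehyde | O=Cc1c(CC=C(C)C)c(O[Si](C(C)C)(C(C)C)C(C)C)cc2c1CCC(C)(C)O2 | intermediate
17 | 5-ethynyl-2,2-dimethyl-6-(3-methylbut-2-enyl)-7-(triisopropylsilyloxy)chroman | C#Cc1c(CC=C(C)C)c(O[Si](C(C)C)(C(C)C)C(C)C)cc2c1CCC(C)(C)O2 | intermediate
18 | phloroglucinol (benzene-1,3,5-triol) | Oc1cc(O)cc(O)c1 | starting material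
19 | 5-(triisopropylsilyloxy)benzene-1,3-diol | Oc1cc(O)cc(O[Si](C(C)C)(C(C)C)C(C)C)c1 | intermediate
20 | [3,5-bis(methoxymethoxy)phenoxy]triisopropylsilane | COCOc1cc(OCOC)cc(O[Si](C(C)C)(C(C)C)C(C)C)c1 | intermediate
21 | [2,6-bis(methoxymethoxy)-4-(triisopropylsilyloxy)phenyl]lithium | [Li]c1c(OCOC)cc(O[Si](C(C)C)(C(C)C)C(C)C)cc1OCOC | intermediate
22 | 2-[2,6-bis(methoxymethoxy)-4-(triisopropylsilyloxy)phenyl]-4,4,5,5-tetramethyl-1,3,2-dioxaborolane | COCOc1cc(O[Si](C(C)C)(C(C)C)C(C)C)cc(OCOC)c1B1OC(C)(C)C(C)(C)O1 | intermediate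
23 | ethyl N,N-diisopropylcarbamate | CCOC(=O)N(C(C)C)C(C)C | starting material
24 | [(1R)-1-(N,N-diisopropylcarbamoyloxy)ethyl]lithium | C[C@@H]([Li])OC(=O)N(C(C)C)C(C)C | intermediate
25 | lithium boronate complex of 22 with 24 (boron bears the aryl group, the pinacolato ligand and the (1R)-1-(diisopropylcarbamoyloxy)ethyl group) | [Li+].C[C@@H]([B-]1(c2c(OCOC)cc(O[Si](C(C)C)(C(C)C)C(C)C)cc2OCOC)OC(C)(C)C(C)(C)O1)OC(=O)N(C(C)C)C(C)C | intermediate
26 | 2-{(1S)-1-[2,6-bis(methoxymethoxy)-4-(triisopropylsilyloxy)phenyl]ethyl}-4,4,5,5-tetramethyl-1,3,2-dioxaborolane | C[C@@H](c1c(OCOC)cc(O[Si](C(C)C)(C(C)C)C(C)C)cc1OCOC)B1OC(C)(C)C(C)(C)O1 | intermediate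
27 | 2-bromopropene | C=C(C)Br | starting material
28 | isopropenyllithium | C=C(C)[Li] | intermediate
29 | lithium isopropenylboronate complex of 26 (boron bears isopropenyl, the (1S)-1-arylethyl group and the pinacolato ligand) | [Li+].C=C(C)[B-]1([C@@H](C)c2c(OCOC)cc(O[Si](C(C)C)(C(C)C)C(C)C)cc2OCOC)OC(C)(C)C(C)(C)O1 | intermediate
30 | {3,5-bis(methoxymethoxy)-4-[(2R)-3-methylbut-3-en-2-yl]phenoxy}triisopropylsilane | C=C(C)[C@@H](C)c1c(OCOC)cc(O[Si](C(C)C)(C(C)C)C(C)C)cc1OCOC | intermediate
31 | {2-iodo-3,5-bis(methoxymethoxy)-4-[(2R)-3-methylbut-3-en-2-yl]phenoxy}triisopropylsilane | C=C(C)[C@@H](C)c1c(OCOC)cc(O[Si](C(C)C)(C(C)C)C(C)C)c(I)c1OCOC | intermediate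
32 | {2-iodo-4-[(2R)-3-methylbut-3-en-2-yl]-3,5-bis(trimethylsilyloxy)phenoxy}triisopropylsilane | C=C(C)[C@@H](C)c1c(O[Si](C)(C)C)cc(O[Si](C(C)C)(C(C)C)C(C)C)c(I)c1O[Si](C)(C)C | intermediate
33 | 4-iodo-2-[(2R)-3-methylbut-3-en-2-yl]-5-(triisopropylsilyloxy)benzene-1,3-diol | C=C(C)[C@@H](C)c1c(O)cc(O[Si](C(C)C)(C(C)C)C(C)C)c(I)c1O | intermediate
34 | 4-{[2,2-dimethyl-6-(3-methylbut-2-enyl)-7-(triisopropylsilyloxy)chroman-5-yl]ethynyl}-2-[(2R)-3-methylbut-3-en-2-yl]-5-(triisopropylsilyloxy)benzene-1,3-diol | C=C(C)[C@@H](C)c1c(O)cc(O[Si](C(C)C)(C(C)C)C(C)C)c(C#Cc2c(CC=C(C)C)c(O[Si](C(C)C)(C(C)C)C(C)C)cc3c2CCC(C)(C)O3)c1O | intermediate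
35 | 2-[2,2-dimethyl-6-(3-methylbut-2-enyl)-7-(triisopropylsilyloxy)chroman-5-yl]-7-[(2R)-3-methylbut-3-en-2-yl]-4-(triisopropylsilyloxy)-1-benzofuran-6-ol | C=C(C)[C@@H](C)c1c(O)cc(O[Si](C(C)C)(C(C)C)C(C)C)c2cc(-c3c(CC=C(C)C)c(O[Si](C(C)C)(C(C)C)C(C)C)cc4c3CCC(C)(C)O4)oc12 | intermediate
36 | 2-[7-hydroxy-2,2-dimethyl-6-(3-methylbut-2-enyl)chroman-5-yl]-7-[(2R)-3-methylbut-3-en-2-yl]-1-benzofuran-4,6-diol | C=C(C)[C@@H](C)c1c(O)cc(O)c2cc(-c3c(CC=C(C)C)c(O)cc4c3CCC(C)(C)O4)oc12 | target

Total step count: 20 steps.
Longest linear sequence: 13 steps (steps 1 to 11, then 19 and 20); the ring A branch (steps 12 to 18) joins at step 19.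

Steps most likely to fail

Step 9. Self-condensation of the quinone methide, or its capture by the prenyl alkene of a second molecule, may outpace cycloaddition to the weakly nucleophilic alkene, which partitions into the gas phase. Fallback, setting out from 11: the quinone methide is generated in neat 2-methoxypropene (sealed tube, 110 °C). This electron-rich enol ether should trap it much faster and with the same orientation, giving racemic 5-bromo-2-methoxy-2-methyl-6-(3-methylbut-2-enyl)-7-(triisopropylsilyloxy)chroman F1. AlMe3 (CH2Cl2, −78 °C → rt) should then replace the ketal methoxy group by methyl through the cyclic oxocarbenium ion, which returns the route at 14.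

Step 15. Formation of the boronate complex at the doubly ortho-substituted boron may be slow, or the 1,2-migration incomplete, with decay of the lithiated carbamate and loss of enantiomeric purity. Fallback, setting out from 20: Matteson homologation replaces the carbamate chemistry. Methylboronic acid and (1S,2S)-1,2-dicyclohexylethane-1,2-diol give (4S,5S)-4,5-dicyclohexyl-2-methyl-1,3,2-dioxaborolane F2. LiCHCl2 with ZnCl2 (THF, −100 °C → rt) inserts a chloromethine unit under control of the diol to give (4S,5S)-2-[(1R)-1-chloroethyl]-4,5-dicyclohexyl-1,3,2-dioxaborolane F3. Compound 20 is lithiated as in step 14, the aryllithium 21 adds to the boron of F3, and ZnCl2-assisted migration of the aryl group displaces chloride with inversion. This gives (4S,5S)-2-{(1S)-1-[2,6-bis(methoxymethoxy)-4-(triisopropylsilyloxy)phenyl]ethyl}-4,5-dicyclohexyl-1,3,2-dioxaborolane F4, which takes the place of 26 in the Zweifel olefination and returns the route at 30.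

Step 19. Protodeiodination or oxidation of the electron-rich iodoresorcinol under the basic copper conditions, alkyne homocoupling, or stalling at the alkynylphenol (attack of oxygen on the hindered alkyne carbon is slow) may erode the union. Fallback, setting out from 31 and 17: coupling and ring closure are separated. Sonogashira coupling on the MOM-protected iodide (Pd(PPh3)2Cl2, CuI, Et3N, DMF, 60 °C) gives triisopropyl{2-{[2,2-dimethyl-6-(3-methylbut-2-enyl)-7-(triisopropylsilyloxy)chroman-5-yl]ethynyl}-3,5-bis(methoxymethoxy)-4-[(2R)-3-methylbut-3-en-2-yl]phenoxy}silane F5. MOM removal as in step 18 gives 34 as an isolated compound, and CuI with Et3N in DMF at 80 °C (5-endo-dig closure of the phenoxide onto the alkyne) returns the route at 35.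

Further compounds
F1 | step 9 | 5-bromo-2-methoxy-2-methyl-6-(3-methylbut-2-enyl)-7-(triisopropylsilyloxy)chroman (racemic at C2) | COC1(C)CCc2c(Br)c(CC=C(C)C)c(O[Si](C(C)C)(C(C)C)C(C)C)cc2O1
F2 | step 15 | (4S,5S)-4,5-dicyclohexyl-2-methyl-1,3,2-dioxaborolane | CB1O[C@@H](C2CCCCC2)[C@H](C2CCCCC2)O1
F3 | step 15 | (4S,5S)-2-[(1R)-1-chloroethyl]-4,5-dicyclohexyl-1,3,2-dioxaborolane | C[C@H](Cl)B1O[C@@H](C2CCCCC2)[C@H](C2CCCCC2)O1
F4 | step 15 | (4S,5S)-2-{(1S)-1-[2,6-bis(methoxymethoxy)-4-(triisopropylsilyloxy)phenyl]ethyl}-4,5-dicyclohexyl-1,3,2-dioxaborolane | C[C@@H](c1c(OCOC)cc(O[Si](C(C)C)(C(C)C)C(C)C)cc1OCOC)B1O[C@@H](C2CCCCC2)[C@H](C2CCCCC2)O1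
F5 | step 19 | triisopropyl{2-{[2,2-dimethyl-6-(3-methylbut-2-enyl)-7-(triisopropylsilyloxy)chroman-5-yl]ethynyl}-3,5-bis(methoxymethoxy)-4-[(2R)-3-methylbut-3-en-2-yl]phenoxy}silane | C=C(C)[C@@H](C)c1c(OCOC)cc(O[Si](C(C)C)(C(C)C)C(C)C)c(C#Cc2c(CC=C(C)C)c(O[Si](C(C)C)(C(C)C)C(C)C)cc3c2CCC(C)(C)O3)c1OCOC
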